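**Retrosynthetic overview**

1. Target triacid ⇐ its trimethyl ester (thiolate demethylation); 15β‑OH from Luche reduction of the 15‑oxo‑16‑ene.
2. Ring D last: 5‑exo vinyl‑radical closure of a C15 ethynyl carbinol onto the C12=C13 alkene.
3. Ring A third: 1,3‑dibromopropane stitched between C10 and C4 after ring C is in place, then C4 methylation and reduction of the C5=C6 enoate.
4. Ring C second: catalytic asymmetric ionic Diels–Alder of butadiene with an achiral cyclopentadienyl acetal (sets C8 and C9).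
5. Ring B first: C‑alkylation of trimethyl methanetricarboxylate with a γ‑bromo enoate, then vinylogous Dieckmann closure and O‑triflation.

Assumption: gibberellane locants are used for all intermediates; α is the face of ring B carrying C20 and C14, β the face carrying H‑5, H‑9, C7 and C15; the 15β‑hydroxyl is endo on ring D (anti to C14); the acid enantiomer in step 4 is the one that gives 9 as drawn (the mirror‑image acid gives ent‑9).

The route is a paper design; none of it has been run.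

**Step 1**
Reactants: 1 3‑bromo‑1,1‑dimethoxypropan‑2‑one; 2 methyl (triphenylphosphoranylidene)acetate
Product: 3 methyl 4‑bromo‑3‑(dimethoxymethyl)but‑2‑enoate (E/Z mixture)
Conditions: toluene, 25 → 60 °C
Reagents that add atoms: none
Why: Wittig olefination of the activated ketone by a stabilised ylide; the alkene geometry is irrelevant because the double bond is transposed in step 3.

**Step 2**
Reactants: 3 methyl 4‑bromo‑3‑(dimethoxymethyl)but‑2‑enoate; 4 trimethyl methanetricarboxylate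
Product: 5 trimethyl 3‑(dimethoxymethyl)‑5‑methoxy‑5‑oxopent‑3‑ene‑1,1,1‑tricarboxylate
Conditions: K2CO3, DMF, 25 °C
Reagents that add atoms: none
Why: SN2 C‑alkylation of the soft, non‑basic tricarboxylate anion at the primary allylic bromide forms C9–C10.

**Step 3**
Reactants: 5 tetraester acetal
Product: 7 trimethyl 3‑(dimethoxymethyl)‑5‑[(trifluoromethanesulfonyl)oxy]cyclopenta‑2,4‑diene‑1,1,4‑tricarboxylate, via potassium enolate 6 (not isolated)
Conditions: KN(SiMe3)2 (1.1 equiv), THF, −78 → −20 °C; then PhNTf2, −78 → 0 °C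
Reagents that add atoms: N‑phenylbis(trifluoromethanesulfonimide), O=S(=O)(N(c1ccccc1)S(=O)(=O)C(F)(F)F)C(F)(F)F
Why: Vinylogous Dieckmann condensation: γ‑deprotonation at C9 gives a dienolate whose α‑carbon (C6) acylates on one of three equivalent esters (that carbonyl becomes C5, closing ring B), the acidic product consumes the methoxide and is O‑triflated, and the two remaining esters keep C10 achiral and block hydrogen shifts in the diene.

**Step 4**
Reactants: 7 cyclopentadienyl triflate acetal; 8 buta‑1,3‑diene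
Product: 9 cis‑fused ring B/C acetal (trimethyl 3a‑(dimethoxymethyl)‑2‑[(trifluoromethanesulfonyl)oxy]‑3a,4,7,7a‑tetrahydro‑1H‑indene‑1,1,3‑tricarboxylate; 9β‑H; 8β‑CH(OMe)2)
Conditions: IDPi Brønsted acid (imidodiphosphorimidate, 5 mol %, the enantiomer that gives 9), butadiene (10 equiv), CH2Cl2, −78 → −50 °C; Et3N quench
Reagents that add atoms: none
Why: Proposed new method: the confined chiral acid ionises the dimethyl acetal to an O‑methyl vinyl‑oxocarbenium ion held as a contact ion pair with the chiral anion, butadiene adds suprafacially across the activated C8=C9 bond (so C14 and C11 arrive cis), and the new oxocarbenium recaptures methanol to return the acetal and the acid, so the anion differentiates the enantiotopic faces of this planar achiral cation and sets C8 and C9 as the first stereocentres; the closest known reaction type is the Brønsted‑acid‑catalysed ionic (Gassman‑type) Diels–Alder reaction of α,β‑unsaturated acetals together with IDPi‑catalysed Diels–Alder reactions of unsaturated carbonyl compounds.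

**Step 5**
Reactants: 9 ring B/C triflate acetal; 10 methyl bromoacetate
Product: 12 trimethyl cis‑3a‑(dimethoxymethyl)‑2‑(2‑methoxy‑2‑oxoethyl)‑3a,4,7,7a‑tetrahydro‑1H‑indene‑1,1,3‑tricarboxylate, via Reformatsky reagent 11 (not isolated)
Conditions: Zn dust (Me3SiCl‑activated), THF, 25 °C; then 9, Pd(PPh3)4 (5 mol %), THF, 60 °C
Reagents that add atoms: none
Why: Negishi cross‑coupling of the β‑triflyloxy enoate with the zinc enolate installs C4 and C19 on C5; 9 has no acidic C–H to quench the reagent.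

**Step 6**
Reactants: 12 gem‑diester
Product: 13 dimethyl cis‑3a‑(dimethoxymethyl)‑2‑(2‑methoxy‑2‑oxoethyl)‑3a,4,7,7a‑tetrahydro‑1H‑indene‑1,3‑dicarboxylate (C10 epimers)
Conditions: LiCl, H2O, DMSO, 130 °C
Reagents that add atoms: none
Why: Krapcho dealkoxycarbonylation removes one ester of the only geminal pair (C10), leaving C20, while the non‑geminal C7 and C19 esters are not activated enough to react; the C10 configuration is irrelevant because it is re‑enolised in step 7.

**Step 7**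
Reactants: 13 diester; 14 1,3‑dibromopropane
Product: 16 trimethyl 8a‑(dimethoxymethyl)‑1‑methyl‑1,2,3,4,4b,5,8,8a‑octahydro‑4aH‑fluorene‑1,4a,9‑tricarboxylate (4β‑Me; 4α‑CO2Me; 10α‑CO2Me; C5=C6 enoate; 8β‑CH(OMe)2; 9β‑H; C12=C13), via ring‑A‑closed triester 15 (not isolated)
Conditions: NaH (2.2 equiv), 1,3‑dibromopropane, THF/DMF, 0 → 25 °C; then NaH (1.2 equiv), MeI, 0 → 25 °C
Reagents that add atoms: iodomethane, CI
Why: Double C‑alkylation of the two vinylogous ester anions (C4 and C10) closes ring A; C1 enters C10 on the β face trans to C11 (convex face of the cis‑fused B/C bicycle) so C20 ends α, C6 is shielded on both faces by the C8 substituents, and MeI then attacks the C4–C5–C6 dienolate anti to the 10α‑ester to give 4β‑Me/4α‑CO2Me.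

**Step 8**
Reactants: 16 tricyclic enoate acetal
Product: 17 trimethyl 8a‑(dimethoxymethyl)‑1‑methyl‑1,2,3,4,4b,5,8,8a,9,9a‑decahydro‑4aH‑fluorene‑1,4a,9‑tricarboxylate (5β‑H; 6β‑CO2Me)
Conditions: Mg turnings, MeOH, 25 °C; then NaOMe (0.2 equiv), MeOH, 50 °C
Reagents that add atoms: none
Why: Dissolving‑metal (Mg/MeOH) conjugate reduction of the enoate protonates C5 from the β face (the α face is screened by the 4α‑ and 10α‑esters) to give the trans A/B fusion, and methoxide equilibrates C6 to the more stable 6β‑ester (trans to C4).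

**Step 9**
Reactants: 17 saturated triester acetal
Product: 18 trimethyl 8a‑formyl‑1‑methyl‑1,2,3,4,4b,5,8,8a,9,9a‑decahydro‑4aH‑fluorene‑1,4a,9‑tricarboxylate
Conditions: 1 M HCl, THF, 40 °C
Reagents that add atoms: water, O
Why: Acid hydrolysis of the dimethyl acetal unmasks the C15 aldehyde; the methyl esters and the alkene are inert.

**Step 10**
Reactants: 18 aldehyde; 19 ethynylmagnesium bromide
Product: 20 trimethyl 8a‑(1‑hydroxyprop‑2‑yn‑1‑yl)‑1‑methyl‑1,2,3,4,4b,5,8,8a,9,9a‑decahydro‑4aH‑fluorene‑1,4a,9‑tricarboxylate (C15 epimers)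
Conditions: HC≡CMgBr (3 equiv), THF, −78 °C; AcOH quench at −78 °C
Reagents that add atoms: none
Why: Grignard addition to the non‑enolisable neopentyl aldehyde; the C15 configuration is immaterial (converged in steps 12–13) and the cold acidic quench prevents the alkoxide from lactonising onto the 6β‑ester.

**Step 11**
Reactants: 20 propargylic alcohols; 21 tributyltin hydride
Product: 23 trimethyl 15‑hydroxygibberell‑16‑ene‑7,19,20‑trioate (C15 epimers), via vinylstannane 22 (not isolated)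
Conditions: Bu3SnH (2 equiv, 0.3 M), AIBN, benzene, 80 °C; then TsOH·H2O, CH2Cl2, 0 °C
Reagents that add atoms: none
Why: Stannyl‑radical addition to the terminal alkyne carbon and 5‑exo‑trig closure of the vinyl radical onto C13 builds ring D (the short tether can only bridge cis, fixing C13), the high stannane concentration traps the bicyclo[3.2.1] radical before homoallyl rearrangement, and protodestannylation reveals the 16‑methylene.

**Step 12**
Reactants: 23 epimeric 15‑alcohols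
Product: 24 trimethyl 15‑oxogibberell‑16‑ene‑7,19,20‑trioate (16‑methylene‑15‑ketone)
Conditions: Dess–Martin periodinane, CH2Cl2, 25 °C
Reagents that add atoms: none
Why: Dess–Martin oxidation converts both allylic alcohol epimers into a single enone.

**Step 13**
Reactants: 24 enone
Product: 25 trimethyl 15β‑hydroxygibberell‑16‑ene‑7,19,20‑trioate (the target trimethyl ester)
Conditions: NaBH4, CeCl3·7H2O, MeOH, −78 °C
Reagents that add atoms: none
Why: Luche 1,2‑reduction; hydride attacks the 15‑ketone from the exo face (the side of the C14 bridge), away from the C9–C11–C12 bridge, so the hydroxyl ends endo, which is the 15β configuration.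

**Step 14**
Reactants: 25 target trimethyl ester
Product: 26 15β‑hydroxygibberell‑16‑ene‑7,19,20‑trioic acid (the target gibberellin)
Conditions: NaSEt (excess), DMF, 100 °C; then aq. H3PO4 to pH 3, 0 °C
Reagents that add atoms: none
Why: Thiolate SN2 O‑demethylation cleaves all three methyl esters, including the hindered C19 and C20 esters, without touching the allylic alcohol or any stereocentre.

**Compound list**

1 | 3‑bromo‑1,1‑dimethoxypropan‑2‑one | COC(OC)C(=O)CBr | starting material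
2 | methyl (triphenylphosphoranylidene)acetate | COC(=O)C=P(c1ccccc1)(c1ccccc1)c1ccccc1 | starting material
3 | methyl 4‑bromo‑3‑(dimethoxymethyl)but‑2‑enoate (E/Z mixture) | COC(=O)C=C(CBr)C(OC)OC | intermediate
4 | trimethyl methanetricarboxylate | COC(=O)C(C(=O)OC)C(=O)OC | starting material
5 | trimethyl 3‑(dimethoxymethyl)‑5‑methoxy‑5‑oxopent‑3‑ene‑1,1,1‑tricarboxylate (E/Z mixture) | COC(=O)C=C(CC(C(=O)OC)(C(=O)OC)C(=O)OC)C(OC)OC | intermediate
6 | potassium enolate of trimethyl 3‑(dimethoxymethyl)‑5‑hydroxycyclopenta‑2,4‑diene‑1,1,4‑tricarboxylate | COC(=O)C1=C([O-])C(C(=O)OC)(C(=O)OC)C=C1C(OC)OC.[K+] | intermediate (not isolated)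
7 | trimethyl 3‑(dimethoxymethyl)‑5‑[(trifluoromethanesulfonyl)oxy]cyclopenta‑2,4‑diene‑1,1,4‑tricarboxylate | COC(=O)C1=C(OS(=O)(=O)C(F)(F)F)C(C(=O)OC)(C(=O)OC)C=C1C(OC)OC | intermediate
8 | buta‑1,3‑diene | C=CC=C | starting material
9 | trimethyl cis‑3a‑(dimethoxymethyl)‑2‑[(trifluoromethanesulfonyl)oxy]‑3a,4,7,7a‑tetrahydro‑1H‑indene‑1,1,3‑tricarboxylate (9β‑H; 8β‑CH(OMe)2) | C1=CC[C@H]2C(C(=O)OC)(C(=O)OC)C(OS(=O)(=O)C(F)(F)F)=C(C(=O)OC)[C@]2(C1)C(OC)OC | intermediate
10 | methyl bromoacetate | COC(=O)CBr | starting material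
11 | (2‑methoxy‑2‑oxoethyl)zinc bromide | COC(=O)C[Zn]Br | intermediate (not isolated)
12 | trimethyl cis‑3a‑(dimethoxymethyl)‑2‑(2‑methoxy‑2‑oxoethyl)‑3a,4,7,7a‑tetrahydro‑1H‑indene‑1,1,3‑tricarboxylate | C1=CC[C@H]2C(C(=O)OC)(C(=O)OC)C(CC(=O)OC)=C(C(=O)OC)[C@]2(C1)C(OC)OC | intermediate
13 | dimethyl cis‑3a‑(dimethoxymethyl)‑2‑(2‑methoxy‑2‑oxoethyl)‑3a,4,7,7a‑tetrahydro‑1H‑indene‑1,3‑dicarboxylate (C10 epimers) | C1=CC[C@H]2C(C(=O)OC)C(CC(=O)OC)=C(C(=O)OC)[C@]2(C1)C(OC)OC | intermediate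
14 | 1,3‑dibromopropane | BrCCCBr | starting material
15 | trimethyl 8a‑(dimethoxymethyl)‑1,2,3,4,4b,5,8,8a‑octahydro‑4aH‑fluorene‑1,4a,9‑tricarboxylate (10α‑CO2Me; C4 epimers) | C1=CC[C@H]2[C@]3(C(=O)OC)CCCC(C(=O)OC)C3=C(C(=O)OC)[C@]2(C1)C(OC)OC | intermediate (not isolated)
16 | trimethyl 8a‑(dimethoxymethyl)‑1‑methyl‑1,2,3,4,4b,5,8,8a‑octahydro‑4aH‑fluorene‑1,4a,9‑tricarboxylate (4β‑Me; 4α‑CO2Me; 10α‑CO2Me; 8β‑CH(OMe)2; 9β‑H) | C1=CC[C@H]2[C@]3(C(=O)OC)CCC[C@@](C)(C(=O)OC)C3=C(C(=O)OC)[C@]2(C1)C(OC)OC | intermediate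
17 | trimethyl 8a‑(dimethoxymethyl)‑1‑methyl‑1,2,3,4,4b,5,8,8a,9,9a‑decahydro‑4aH‑fluorene‑1,4a,9‑tricarboxylate (5β‑H; 6β‑CO2Me) | C1=CC[C@H]2[C@]3(C(=O)OC)CCC[C@@](C)(C(=O)OC)[C@H]3[C@H](C(=O)OC)[C@]2(C1)C(OC)OC | intermediate
18 | trimethyl 8a‑formyl‑1‑methyl‑1,2,3,4,4b,5,8,8a,9,9a‑decahydro‑4aH‑fluorene‑1,4a,9‑tricarboxylate | C1=CC[C@H]2[C@]3(C(=O)OC)CCC[C@@](C)(C(=O)OC)[C@H]3[C@H](C(=O)OC)[C@]2(C1)C=O | intermediate
19 | ethynylmagnesium bromide | C#C[Mg]Br | starting material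
20 | trimethyl 8a‑(1‑hydroxyprop‑2‑yn‑1‑yl)‑1‑methyl‑1,2,3,4,4b,5,8,8a,9,9a‑decahydro‑4aH‑fluorene‑1,4a,9‑tricarboxylate (C15 epimers) | C1=CC[C@H]2[C@]3(C(=O)OC)CCC[C@@](C)(C(=O)OC)[C@H]3[C@H](C(=O)OC)[C@]2(C1)C(O)C#C | intermediate
21 | tributyltin hydride | CCCC[SnH](CCCC)CCCC | starting material
22 | trimethyl 15‑hydroxy‑17‑(tributylstannyl)gibberell‑16‑ene‑7,19,20‑trioate (C15 epimers) | CCCC[Sn](CCCC)(CCCC)C=C1[C@@H]2CC[C@H]3[C@]4(C(=O)OC)CCC[C@@](C)(C(=O)OC)[C@H]4[C@H](C(=O)OC)[C@]3(C2)C1O | intermediate (not isolated)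
23 | trimethyl 15‑hydroxygibberell‑16‑ene‑7,19,20‑trioate (C15 epimers) | C=C1[C@@H]2CC[C@H]3[C@]4(C(=O)OC)CCC[C@@](C)(C(=O)OC)[C@H]4[C@H](C(=O)OC)[C@]3(C2)C1O | intermediate
24 | trimethyl 15‑oxogibberell‑16‑ene‑7,19,20‑trioate | C=C1[C@@H]2CC[C@H]3[C@]4(C(=O)OC)CCC[C@@](C)(C(=O)OC)[C@H]4[C@H](C(=O)OC)[C@]3(C2)C1=O | intermediate
25 | trimethyl 15β‑hydroxygibberell‑16‑ene‑7,19,20‑trioate (the target trimethyl ester) | C=C1[C@@H]2CC[C@H]3[C@]4(C(=O)OC)CCC[C@@](C)(C(=O)OC)[C@H]4[C@H](C(=O)OC)[C@]3(C2)[C@@H]1O | intermediate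
26 | 15β‑hydroxygibberell‑16‑ene‑7,19,20‑trioic acid (the target gibberellin; 4β‑Me; 4α‑CO2H; 10α‑CO2H; 5β‑H; 6β‑CO2H; 9β‑H) | C=C1[C@@H]2CC[C@H]3[C@]4(C(=O)O)CCC[C@@](C)(C(=O)O)[C@H]4[C@H](C(=O)O)[C@]3(C2)[C@@H]1O | target

**Totals**

Total step count: 14. Longest linear sequence: 14 steps (1 → 3 → 5 → 7 → 9 → 12 → 13 → 16 → 17 → 18 → 20 → 23 → 24 → 25 → 26).

**Three steps most likely to fail**

Step 4 (the proposed asymmetric ionic Diels–Alder; ionisation of the electron‑poor acetal, turnover and enantiocontrol are all untested). The fallback sets out from 7. The acetal is hydrolysed (CF3CO2H, wet CH2Cl2, 0 °C) to the enal trimethyl 3‑formyl‑5‑[(trifluoromethanesulfonyl)oxy]cyclopenta‑2,4‑diene‑1,1,4‑tricarboxylate F1. F1 is then combined with butadiene under an established chiral oxazaborolidinium triflimide catalyst (from (S)‑α,α‑diphenylprolinol, o‑tolylboroxine and Tf2NH; CH2Cl2, −78 °C), a known enal activation mode, to give the aldehyde adduct trimethyl cis‑3a‑formyl‑2‑[(trifluoromethanesulfonyl)oxy]‑3a,4,7,7a‑tetrahydro‑1H‑indene‑1,1,3‑tricarboxylate F2. Re‑acetalisation with HC(OMe)3, MeOH and cat. TsOH brings the material back to the route at 9.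

Step 5 (Negishi coupling at a tetrasubstituted vinyl triflate flanked by a quaternary carbon). The fallback sets out from 9 and replaces the cross‑coupling by addition–elimination. The sodium salt NaCH(CO2Me)2 (from NaH and dimethyl malonate, THF, 0 → 40 °C) displaces the triflate of the β‑triflyloxy enoate to give trimethyl cis‑2‑[bis(methoxycarbonyl)methyl]‑3a‑(dimethoxymethyl)‑3a,4,7,7a‑tetrahydro‑1H‑indene‑1,1,3‑tricarboxylate F3. A double Krapcho reaction (LiCl, H2O, DMSO, 140 °C) then removes one ester from each geminal pair, and the route is rejoined at 13 (12 is bypassed).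

Step 7 (one‑pot annulation; risk of cyclobutane formation at C4, C6 alkylation or oligomers). The fallback sets out from 12, where the C4 methylene is the only acidic site, and secures the order of bond formation. Alkylation with 1‑bromo‑3‑chloropropane (K2CO3, DMF) gives trimethyl cis‑2‑(5‑chloro‑1‑methoxy‑1‑oxopentan‑2‑yl)‑3a‑(dimethoxymethyl)‑3a,4,7,7a‑tetrahydro‑1H‑indene‑1,1,3‑tricarboxylate F4. Krapcho dealkoxycarbonylation (LiCl, H2O, DMSO, 130 °C) gives the C10–H compound dimethyl cis‑2‑(5‑chloro‑1‑methoxy‑1‑oxopentan‑2‑yl)‑3a‑(dimethoxymethyl)‑3a,4,7,7a‑tetrahydro‑1H‑indene‑1,3‑dicarboxylate F5. NaH with cat. NaI in THF then closes C10–C1 from the β face, and the route is rejoined at 15, which is methylated (NaH, MeI) to 16 as in step 7.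

**Further compounds**

F1 | step 4 | trimethyl 3‑formyl‑5‑[(trifluoromethanesulfonyl)oxy]cyclopenta‑2,4‑diene‑1,1,4‑tricarboxylate | COC(=O)C1=C(OS(=O)(=O)C(F)(F)F)C(C(=O)OC)(C(=O)OC)C=C1C=O
F2 | step 4 | trimethyl cis‑3a‑formyl‑2‑[(trifluoromethanesulfonyl)oxy]‑3a,4,7,7a‑tetrahydro‑1H‑indene‑1,1,3‑tricarboxylate | C1=CC[C@H]2C(C(=O)OC)(C(=O)OC)C(OS(=O)(=O)C(F)(F)F)=C(C(=O)OC)[C@]2(C1)C=O
F3 | step 5 | trimethyl cis‑2‑[bis(methoxycarbonyl)methyl]‑3a‑(dimethoxymethyl)‑3a,4,7,7a‑tetrahydro‑1H‑indene‑1,1,3‑tricarboxylate | C1=CC[C@H]2C(C(=O)OC)(C(=O)OC)C(C(C(=O)OC)C(=O)OC)=C(C(=O)OC)[C@]2(C1)C(OC)OC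
F4 | step 7 | trimethyl cis‑2‑(5‑chloro‑1‑methoxy‑1‑oxopentan‑2‑yl)‑3a‑(dimethoxymethyl)‑3a,4,7,7a‑tetrahydro‑1H‑indene‑1,1,3‑tricarboxylate | C1=CC[C@H]2C(C(=O)OC)(C(=O)OC)C(C(CCCCl)C(=O)OC)=C(C(=O)OC)[C@]2(C1)C(OC)OC
F5 | step 7 | dimethyl cis‑2‑(5‑chloro‑1‑methoxy‑1‑oxopentan‑2‑yl)‑3a‑(dimethoxymethyl)‑3a,4,7,7a‑tetrahydro‑1H‑indene‑1,3‑dicarboxylate | C1=CC[C@H]2C(C(=O)OC)C(C(CCCCl)C(=O)OC)=C(C(=O)OC)[C@]2(C1)C(OC)OC
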